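## Structural features

The target is a 3,3''-linked biflavanone: two 5,7-dihydroxychroman-4-one halves (rings A/C and A''/C'') joined by the single bond C3–C3'', with a 4-methoxyphenyl ring B on C2 and a 4-hydroxyphenyl ring B'' on C2''. The four stereocentres C2, C3, C3'' and C2'' are contiguous: the anisyl half is 2,3-cis (2S,3S) and the hydroxyphenyl half is 2,3-trans (2''R,3''S). C3 and C3'' are each α to a ketone and β to a ring oxygen on a benzylic carbon, so enolisation or reversible ring opening can erase C2/C3, and the cis half, being the less stable one, must never meet equilibrating base or acid. Five phenols have to be carried in protected form while one methyl ether stays, and the p-oxygenated benzylic C–O bonds at C2 and C2'' ionise easily under acid. The real difficulty is therefore not ring construction but the unsymmetrical stereotetrad around the crowded C3–C3'' bond: two different B rings, one cis and one trans half, no symmetry element. The key step uses the fact that C4–C3–C3''–C4'' is a succinic acid chain with O1 (on C2) γ to C4'' and O1'' (on C2'') γ to C4. The whole tetrad can therefore be kept in a cis-fused 3,7-dioxabicyclo[3.3.0]octane-4,8-dione whose ring-fusion carbons C3/C3'' cannot invert, a 2,3-cis half appearing as an exo aryl group and a 2,3-trans half as an endo aryl group. Because rings A and A'' are identical, C4–C4a and C4''–C4a'' can both come from one ortho-fluoro aryl nucleophile, whose fluorine later leaves when O1 and O1'' close rings C and C''.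

## Logic of the disconnections

27 ⇒ 26. Cut: the five O–CH2Ph bonds of 26. Reason: the phenols must be masked through organolithium and alkoxide chemistry, and benzyl ethers leave under neutral hydrogenolysis, which a 2,3-cis-flavanone tolerates. Gain: none in skeleton, but 26 has no acidic O–H. Demand: the methyl ether, both ketones and the benzylic ring C–O bonds must survive Pd/C and hydrogen.

26 ⇒ 24. Cut: O1–C8a and O1''–C8a''. Reason: both are aryl–oxygen bonds ortho to a ketone, hence SNAr sites if C8a and C8a'' carry fluorine; the bonds C2–O1 and C2''–O1'' stay intact, and with them the configuration at C2 and C2''. Gain: both pyranone rings disappear and 24 is an open chain. Demand: the alkoxides must cyclise faster than they fragment by retro-aldol cleavage, and no base may outlast ring closure.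

24 ⇒ 17 + two equivalents of 22. Cut: C4–C4a and C4''–C4a''. Reason: these are the two aryl ketone bonds of a 2,3-diaroylsuccinic skeleton, and each hydroxyl of 24 is γ to the opposite carbonyl, so the acyl donor can be the double lactone 17. Gain: the two identical oxygenated rings become one reagent used twice, and 17 holds all four stereocentres in a bicycle that cannot epimerise at C3/C3''. Demand: one addition per carbonyl, no enolisation of 17, no loss of LiF from 22.

22 ⇒ 21 ⇒ 20 ⇒ 18. Cut: C–Li (from C–Br), then C–Br, then two aryl C–O bonds. Reason: direct deprotonation of 20 could occur between the two ethers as well as next to fluorine, whereas electrophilic bromination goes para to an ether and so fixes the site of the metal; the ethers come from SNAr on 18. Gain: 22 is traced to a symmetrical commercial arene in two isolated steps. Demand: substitution of exactly two fluorines, and monobromination.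

17 ⇒ 15. Cut: the acyl–oxygen bond O1''–C4 of lactone B. Reason: an N-acyl oxazolidinone is an acyl donor, so the auxiliary that controlled C3 can be the leaving group of the last lactonisation. Gain: the bicycle opens to a monocyclic lactone with a silyl-protected carbinol. Demand: C3 and C3'' must have the like relation, otherwise the second ring would be trans-fused and would not close.

15 ⇒ 11 + 12. Cut: C2–C3 (aldol) and O1–C4'' (lactone A). Reason: the 2,3-cis half is a syn aldol at C2/C3, which the boron enolate of an imide delivers with known absolute sense. An aldol of a preformed monocyclic lactone enolate was rejected for this bond: the aldehyde would enter trans to the neighbouring carboxyl group, which is the unlike C3/C3'' relation, and correcting it would need enolisation next to an ester that has a β-acyloxy leaving group. Gain: the anisyl carbinol and C3 are removed, leaving an open-chain succinyl bis-imide. Demand: reagent control must override the centres at C3'' and C2'', and the silyl ether must survive the boron triflate.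

11 ⇒ 8 + 9. Cut: N–C4. Reason: the two aldols need auxiliaries of opposite configuration, so they are attached one after the other to a succinic chain whose ends are already different. Gain: return to a mono-imide acid. Demand: acylation without acid, to keep the silyl ether.

8 ⇒ 4 + 5. Cut: C2''–C3''. Reason: the 2,3-trans half is an anti aldol at C2''/C3'', available from the magnesium-catalysed imide aldol with aromatic aldehydes, which also delivers O1'' already silylated. Gain: the chain is reduced to a succinic half-imide. Demand: the free acid must be masked in the flask and the silyl ether kept on work-up.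

4 ⇒ 1 + 2. Cut: N–C4''. Reason: opening a cyclic anhydride with the auxiliary gives the two ends of succinic acid in different form in one step. Gain: commercial materials. Demand: mono-acylation only.

## Other disconnections considered

Alternative 1: The cut is O1''–C2'' in ring C'' of the hydroxyphenyl half. The 2'-hydroxychalcone A1 carries at its α-carbon (C3'') the C3 atom of an all-cis 2-aryl-4-silyloxyflavan. It would close by 6-endo-trig oxa-Michael addition of the phenol under a chiral bifunctional amine/hydrogen-bond-donor catalyst to give A2. C2'' would be set by the catalyst and C3'' by protonation of the enol toward the stable trans arrangement, so both alkene isomers of A1 converge.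
- In its favour: the step is catalytic and makes the trans half along its thermodynamic preference. The cis half is stored as a C4 carbinol with no enolisable C3–H, so base cannot reach it. On this point the alternative is better than the chosen plan, where the cis ring of 26 forms in a basic medium (step 9).
- Against it here: an α-branched chalcone whose α-substituent is a fully substituted flavanyl carbon is a crowded, twisted acceptor. Oxa-Michael additions are reversible, so C2'' can leak through ring opening. Catalyst control must override the stereocentres already in A1. The all-cis 2,3,4-trisubstituted flavan with the C3–C3'' bond has to be built first by chemistry the cut leaves open.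
- Comparison: structurally both plans arrive at the same pentabenzyl ether array. Mechanistically the alternative relies on a reversible conjugate addition steered by a catalyst, the chosen plan on irreversible acylation and SNAr with all centres fixed beforehand in 17. In step economy the alternative needs desilylation, oxidation of C4–OH and hydrogenolysis after its key step, and a separate flavan synthesis plus chalcone assembly before it, which should exceed the ten steps proposed. In convergence and protecting-group scheme it is the equal of the chosen plan.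

Alternative 2: The cuts are O1–C2 and C3–C4 of ring C in the anisyl half. Heating dioxinone A3 would unmask the acylketene A4. Its O=C–C=C=O unit would add as the four-atom partner of a hetero-Diels–Alder reaction to the (Z)-styryl group that the trans-flavanone A5 carries on C3'', giving the dihydropyranone A6. Suprafacial addition to the Z-alkene would give the 2,3-cis relation, and ring A would be aromatised afterwards by ketal hydrolysis and tautomerisation.
- In its favour: two bonds and a ring form in one neutral, thermal step, the cis relation is written into alkene geometry, and no base comes near C3. In bond economy of the key step and in mildness toward the cis half it is better than the chosen plan.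
- Against it here: acylketenes add readily to enol ethers and similar electron-rich alkenes, whereas a 1,2-disubstituted styrene with a branched allylic carbon is a sluggish partner. Dimerisation of A4, Z-to-E isomerisation at the temperature required, or a stepwise zwitterionic path that loses the cis relation are all plausible. The alkene face attacked, which is the C3/C3'' relation, would be controlled only by allylic strain. The closing acid treatment touches a cis-flavanone with a p-methoxybenzylic C2–O1 bond.
- Comparison: structurally the alternative grows ring A of one half from a non-aromatic unit and needs a different synthesis for the other half, while the chosen plan uses 21 twice. Mechanistically it creates C2 and C3 in the key step with uncertain facial control, whereas the chosen key step creates no stereocentre. In step economy it equals the chosen plan after the key step (two steps) but is longer before it, because enantiopure A5 is itself a multi-step target.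

Alternative 3: The cuts are C5–C6, C7–C8 and C4a–C5, so ring A of the anisyl half is removed. Diazoketone A7 is a 2,3-cis-dihydropyran-4-one with a diazoacetyl group on the carbon that becomes C8a. Irradiated with siloxyalkyne A8 it would give phenol A9 by Wolff rearrangement, [2+2] cycloaddition, four-electron ring opening and six-electron ring closure.
- In its favour: the benzannulation is neutral and regiospecific, delivers the 5-hydroxyl free and the 7-oxygen as a silyl ether, and needs no aryl–oxygen bond formation. In regiocontrol of ring A and in avoiding base it equals or betters the chosen plan.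
- Against it here: the C3–H of A7 is as enolisable as in a flavanone, and the cis-dihydropyranone must survive installation of the diazoacetyl group. The other half of A7 contains an aryl ketone and benzyl ethers that absorb light and offer C–H bonds to a carbene. The ketene formed is part of a push–pull enone, which should lower its reactivity in the [2+2] step.
- Comparison: structurally the alternative treats the two identical A rings differently and gives up the symmetry that lets the chosen plan bring in both from one building block. Mechanistically it forms three C–C bonds and a ring in the key step against two C–C bonds and no ring, but on a substrate in which the stereotetrad and the C3–C3'' bond must already exist by other means. In step economy it is longer, since a linear route to A7 precedes the key step and desilylation and hydrogenolysis follow it.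

Key step: step 8

Remark on the chemistry: atom labels of the target (O1, C2, C3, C4, C4a, C8a for the anisyl half, doubly primed for the hydroxyphenyl half) are used for every intermediate.
Remark on the chemistry: 24 is drawn as the open dihydroxy diketone; it may rest as its bis-hemiketal, which base opens in step 9, so both forms are treated as one compound.
Remark on the chemistry: the configuration (1S,2S,5S,6R) of 17 maps onto (2S,3S,3''S,2''R) of the target with no centre inverted on the way (bicycle C1, C2, C5, C6 = target C3, C2, C3'', C2''); 17, 22 and 24 agree with the target atom by atom.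

Step 1
Reactants: 1 (R)-4-benzyl-1,3-oxazolidin-2-one; 2 succinic anhydride
Product: 4 4-[(4R)-4-benzyl-2-oxo-1,3-oxazolidin-3-yl]-4-oxobutanoic acid, via lithium oxazolidinide 3 (not isolated)
Conditions: n-BuLi (1.0 equiv), THF, −78 °C; then 2, −78 → 0 °C; 1 M HCl work-up
Reagents that add atoms: none
Why: Nucleophilic acyl substitution (N-acylation of an oxazolidinone): the lithium oxazolidinide 3 opens the cyclic anhydride; the carboxylate set free is no acylating agent, so only the mono-imide forms, and no stereocentre is made.

Step 2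
Reactants: 4 4-[(4R)-4-benzyl-2-oxo-1,3-oxazolidin-3-yl]-4-oxobutanoic acid; 5 4-(benzyloxy)benzaldehyde
Product: 8 (3S)-4-[(4R)-4-benzyl-2-oxo-1,3-oxazolidin-3-yl]-3-{(R)-[4-(benzyloxy)phenyl][(trimethylsilyl)oxy]methyl}-4-oxobutanoic acid, via trimethylsilyl ester 6 (not isolated), via bis-silyl aldol adduct 7 (not isolated)
Conditions: Et3N (3.2 equiv), Me3SiCl (2.6 equiv), EtOAc, 0 → 23 °C; MgCl2 (0.2 equiv), 5 (1.2 equiv), 23 °C, 24–36 h; then MeOH, pH 5 phosphate buffer, 0 °C
Reagents that add atoms: chlorotrimethylsilane C[Si](C)(C)Cl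
Why: MgCl2-catalysed direct anti-aldol of an N-acyl oxazolidinone (soft enolisation, turnover by silylation of the magnesium aldolate): the chelated Z-enolate is attacked on the face away from the benzyl group through a boat transition state, which with the (R)-auxiliary should give C3''(S) and C2''(R), the anti pair that becomes the trans half. The acid is masked in the flask as silyl ester 6 so that it cannot bind magnesium, and buffered methanolysis of 7 frees the acid while the hindered benzylic silyl ether stays and keeps O1'' from lactonising.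

Step 3
Reactants: 8 (3S)-4-[(4R)-4-benzyl-2-oxo-1,3-oxazolidin-3-yl]-3-{(R)-[4-(benzyloxy)phenyl][(trimethylsilyl)oxy]methyl}-4-oxobutanoic acid; 9 (S)-4-benzyl-1,3-oxazolidin-2-one
Product: 11 (4S)-4-benzyl-3-[(3S)-4-[(4R)-4-benzyl-2-oxo-1,3-oxazolidin-3-yl]-3-{(R)-[4-(benzyloxy)phenyl][(trimethylsilyl)oxy]methyl}-4-oxobutanoyl]-1,3-oxazolidin-2-one, via mixed pivalic anhydride 10 (not isolated)
Conditions: t-BuCOCl (1.05 equiv), Et3N (2.5 equiv), THF, −20 °C; then 9 (1.1 equiv), LiCl (1.2 equiv), −20 → 23 °C
Reagents that add atoms: none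
Why: N-Acylation of an oxazolidinone through a mixed pivalic anhydride with LiCl/Et3N activation; attack goes to the unhindered succinyl carbonyl of 10, the medium is never acidic, and no stereocentre is touched.

Step 4
Reactants: 11 (4S)-4-benzyl-3-[(3S)-4-[(4R)-4-benzyl-2-oxo-1,3-oxazolidin-3-yl]-3-{(R)-[4-(benzyloxy)phenyl][(trimethylsilyl)oxy]methyl}-4-oxobutanoyl]-1,3-oxazolidin-2-one; 12 4-methoxybenzaldehyde
Product: 15 (4S)-4-benzyl-3-{[(2S,3S,4S)-4-{(R)-[4-(benzyloxy)phenyl][(trimethylsilyl)oxy]methyl}-2-(4-methoxyphenyl)-5-oxooxolan-3-yl]carbonyl}-1,3-oxazolidin-2-one, via dibutylboron Z-enolate 13 (not isolated), via syn-aldol bis-imide 14 (not isolated)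
Conditions: Bu2BOTf (1.2 equiv), i-Pr2NEt (1.4 equiv), CH2Cl2, −78 → 0 °C; 12 (1.3 equiv), −78 → 0 °C; pH 7 buffer, MeOH, 30% H2O2, 0 °C; then Et3N, DMAP (0.1 equiv), CH2Cl2, 23 °C
Reagents that add atoms: none
Why: Evans syn-aldol: the dibutylboron Z-enolate 13 reacts through a chair (Zimmerman–Traxler) transition state with the (S)-auxiliary turned away from boron, which should set C3(S) and C2(S), the syn pair of the cis half; only the CH2 next to the (S)-imide is enolised because the C3'' methine is an α-branched imide position. Under Et3N/DMAP the new hydroxyl of 14 acylates itself with the imide at C4'' (5-exo-trig), closing lactone A and releasing the (R)-auxiliary.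

Step 5
Reactants: 15 (4S)-4-benzyl-3-{[(2S,3S,4S)-4-{(R)-[4-(benzyloxy)phenyl][(trimethylsilyl)oxy]methyl}-2-(4-methoxyphenyl)-5-oxooxolan-3-yl]carbonyl}-1,3-oxazolidin-2-one
Product: 17 (1S,2S,5S,6R)-6-[4-(benzyloxy)phenyl]-2-(4-methoxyphenyl)-3,7-dioxabicyclo[3.3.0]octane-4,8-dione, via hydroxy lactone imide 16 (not isolated)
Conditions: Bu4NF/AcOH (1:1, 1.2 equiv), THF, 0 °C; then Et3N, DMAP (0.1 equiv), CH2Cl2, 23 °C
Reagents that add atoms: none
Why: Fluoride desilylation followed by intramolecular O-acylation (5-exo-trig lactonisation with loss of the auxiliary): O1'' can reach C4 only because the two auxiliaries have given C3 and C3'' the like (S,S) relation, and the result is the cis-fused bicycle. C2'' and C3'' are not touched, so the 4-benzyloxyphenyl group ends endo and the 4-methoxyphenyl group exo.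

Step 6
Reactants: 18 1,3,5-trifluorobenzene
Product: 20 1,3-bis(benzyloxy)-5-fluorobenzene, via 1-(benzyloxy)-3,5-difluorobenzene 19 (not isolated)
Conditions: BnOH (2.1 equiv), NaH (2.2 equiv), NMP, 0 → 90 °C
Reagents that add atoms: benzyl alcohol OCc1ccccc1
Why: Two nucleophilic aromatic substitutions of fluoride by benzyloxide (addition–elimination); each alkoxy group makes the ring less electrophilic than the fluorine it replaces, so stoichiometry and temperature should stop the reaction at the bis-ether.

Step 7
Reactants: 20 1,3-bis(benzyloxy)-5-fluorobenzene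
Product: 21 1,5-bis(benzyloxy)-2-bromo-3-fluorobenzene
Conditions: NBS (1.0 equiv), MeCN, 0 → 23 °C
Reagents that add atoms: N-bromosuccinimide O=C1CCC(=O)N1Br
Why: Electrophilic aromatic bromination: the carbon para to one benzyloxy group and ortho to the other is the most activated and is less crowded than the carbon between the two ethers; one equivalent of NBS at 0 °C should stop at the monobromide.

Step 8
Reactants: 17 (1S,2S,5S,6R)-6-[4-(benzyloxy)phenyl]-2-(4-methoxyphenyl)-3,7-dioxabicyclo[3.3.0]octane-4,8-dione; 21 1,5-bis(benzyloxy)-2-bromo-3-fluorobenzene (2.3 equiv)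
Product: 24 (1S,2S,3S,4R)-2,3-bis[2,4-bis(benzyloxy)-6-fluorobenzoyl]-4-[4-(benzyloxy)phenyl]-1-(4-methoxyphenyl)butane-1,4-diol, via 2-fluoro-4,6-bis(benzyloxy)phenyllithium 22 (not isolated), via dilithium bis-hemiketalate 23 (not isolated)
Conditions: 21, n-BuLi (2.2 equiv), THF, −78 °C, 15 min; then 17 in THF added slowly, −78 °C, 2 h; AcOH in THF at −78 °C, then aq. NH4Cl
Reagents that add atoms: none
Why: Bromine–lithium exchange on 21 gives 22, an aryllithium stabilised by its ortho fluorine and ortho oxygen, which at −78 °C should neither lose LiF nor attack the butyl bromide. One molecule of 22 adds to each lactone carbonyl of 17 (nucleophilic addition to an ester carbonyl), forming C4–C4a and C4''–C4a'' and giving the dilithium bis-hemiketalate 23; protonation at −78 °C and ring–chain tautomerism then give 24. The closest known reaction type is the addition of 2,6-disubstituted aryllithiums to γ- and δ-lactones that stops at the lactol, as used for C-aryl glycosides. No ring is closed and no stereocentre is created, since the two hemiketal carbons end as carbonyl carbons. The step needs mono-addition at each carbonyl, which is secured by the persistence of the tetrahedral lithium alkoxide at low temperature and by the two ortho substituents that shield the carbonyl once it forms. It also needs addition to win over deprotonation at C3/C3'', which the modest basicity of the fluorine- and oxygen-stabilised carbanion, the low temperature and the slow addition of 17 to 22 should secure. The stereotetrad is safe because C3 and C3'' stay ring-fusion atoms of a cis-fused bicycle (inversion would demand trans fusion) until both C–C bonds exist and the mixture is quenched cold with a weak acid.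

Step 9
Reactants: 24 (1S,2S,3S,4R)-2,3-bis[2,4-bis(benzyloxy)-6-fluorobenzoyl]-4-[4-(benzyloxy)phenyl]-1-(4-methoxyphenyl)butane-1,4-diol
Product: 26 (2S,3S)-5,7-bis(benzyloxy)-3-[(2R,3S)-5,7-bis(benzyloxy)-2-[4-(benzyloxy)phenyl]-4-oxochroman-3-yl]-2-(4-methoxyphenyl)chroman-4-one, via dipotassium dialkoxide 25 (not isolated)
Conditions: KN(SiMe3)2 (2.05 equiv), THF, −78 → 0 °C; pH 7 buffer
Reagents that add atoms: none
Why: Double intramolecular SNAr (addition–elimination through a Meisenheimer complex) of the benzylic alkoxides of 25 on the ortho-fluoroaryl ketones, each a 6-exo closure in which O1 can reach only C8a and O1'' only C8a'' (the distal arene would need a seven-membered ring). The C–O bonds at C2 and C2'' are not broken, so all four centres are retained, and with 2.05 equivalents of base only KF is left once both rings are closed, so nothing remains to enolise C3 of the cis half.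

Step 10
Reactants: 26 (2S,3S)-5,7-bis(benzyloxy)-3-[(2R,3S)-5,7-bis(benzyloxy)-2-[4-(benzyloxy)phenyl]-4-oxochroman-3-yl]-2-(4-methoxyphenyl)chroman-4-one
Product: 27 (2S,3S)-5,7-dihydroxy-3-[(2R,3S)-5,7-dihydroxy-2-(4-hydroxyphenyl)-4-oxochroman-3-yl]-2-(4-methoxyphenyl)chroman-4-one
Conditions: H2 (1 atm), 10% Pd/C, EtOAc/MeOH, 23 °C
Reagents that add atoms: none
Why: Hydrogenolysis of five benzyl ethers over Pd/C under neutral conditions; the methyl ether, the aryl ketones and the ring C–O bonds at C2/C2'' should be stable, and without acid or base the cis half keeps its configuration.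

Compound list

1 | (R)-4-benzyl-1,3-oxazolidin-2-one | O=C1N[C@H](Cc2ccccc2)CO1 | starting material
2 | succinic anhydride | O=C1CCC(=O)O1 | starting material
3 | lithium (R)-4-benzyl-2-oxo-1,3-oxazolidin-3-ide | [Li]N1[C@H](Cc2ccccc2)COC1=O | intermediate
4 | 4-[(4R)-4-benzyl-2-oxo-1,3-oxazolidin-3-yl]-4-oxobutanoic acid | OC(=O)CCC(=O)N1[C@H](Cc2ccccc2)COC1=O | intermediate
5 | 4-(benzyloxy)benzaldehyde | O=Cc1ccc(OCc2ccccc2)cc1 | starting material
6 | trimethylsilyl 4-[(4R)-4-benzyl-2-oxo-1,3-oxazolidin-3-yl]-4-oxobutanoate | C[Si](C)(C)OC(=O)CCC(=O)N1[C@H](Cc2ccccc2)COC1=O | intermediate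
7 | trimethylsilyl (3S)-4-[(4R)-4-benzyl-2-oxo-1,3-oxazolidin-3-yl]-3-{(R)-[4-(benzyloxy)phenyl][(trimethylsilyl)oxy]methyl}-4-oxobutanoate | C[Si](C)(C)OC(=O)C[C@@H]([C@@H](O[Si](C)(C)C)c1ccc(OCc2ccccc2)cc1)C(=O)N1[C@H](Cc2ccccc2)COC1=O | intermediate
8 | (3S)-4-[(4R)-4-benzyl-2-oxo-1,3-oxazolidin-3-yl]-3-{(R)-[4-(benzyloxy)phenyl][(trimethylsilyl)oxy]methyl}-4-oxobutanoic acid | OC(=O)C[C@@H]([C@@H](O[Si](C)(C)C)c1ccc(OCc2ccccc2)cc1)C(=O)N1[C@H](Cc2ccccc2)COC1=O | intermediate
9 | (S)-4-benzyl-1,3-oxazolidin-2-one | O=C1N[C@@H](Cc2ccccc2)CO1 | starting material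
10 | mixed anhydride of 8 with pivalic acid | CC(C)(C)C(=O)OC(=O)C[C@@H]([C@@H](O[Si](C)(C)C)c1ccc(OCc2ccccc2)cc1)C(=O)N1[C@H](Cc2ccccc2)COC1=O | intermediate
11 | (4S)-4-benzyl-3-[(3S)-4-[(4R)-4-benzyl-2-oxo-1,3-oxazolidin-3-yl]-3-{(R)-[4-(benzyloxy)phenyl][(trimethylsilyl)oxy]methyl}-4-oxobutanoyl]-1,3-oxazolidin-2-one (succinyl bis-imide, (S)-auxiliary on C4, (R)-auxiliary on C4'') | O=C(C[C@@H]([C@@H](O[Si](C)(C)C)c1ccc(OCc2ccccc2)cc1)C(=O)N1[C@H](Cc2ccccc2)COC1=O)N1[C@@H](Cc2ccccc2)COC1=O | intermediate
12 | 4-methoxybenzaldehyde | COc1ccc(C=O)cc1 | starting material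
13 | dibutylboron (Z)-enolate of 11 at C3=C4 | CCCCB(CCCC)O/C(=C\[C@@H]([C@@H](O[Si](C)(C)C)c1ccc(OCc2ccccc2)cc1)C(=O)N1[C@H](Cc2ccccc2)COC1=O)N1[C@@H](Cc2ccccc2)COC1=O | intermediate
14 | (4S)-4-benzyl-3-[(2S,3S)-4-[(4R)-4-benzyl-2-oxo-1,3-oxazolidin-3-yl]-3-{(R)-[4-(benzyloxy)phenyl][(trimethylsilyl)oxy]methyl}-2-[(S)-hydroxy(4-methoxyphenyl)methyl]-4-oxobutanoyl]-1,3-oxazolidin-2-one | COc1ccc(cc1)[C@@H](O)[C@@H](C(=O)N1[C@@H](Cc2ccccc2)COC1=O)[C@@H]([C@@H](O[Si](C)(C)C)c1ccc(OCc2ccccc2)cc1)C(=O)N1[C@H](Cc2ccccc2)COC1=O | intermediate
15 | (4S)-4-benzyl-3-{[(2S,3S,4S)-4-{(R)-[4-(benzyloxy)phenyl][(trimethylsilyl)oxy]methyl}-2-(4-methoxyphenyl)-5-oxooxolan-3-yl]carbonyl}-1,3-oxazolidin-2-one | COc1ccc(cc1)[C@H]1OC(=O)[C@H]([C@@H](O[Si](C)(C)C)c2ccc(OCc3ccccc3)cc2)[C@@H]1C(=O)N1[C@@H](Cc2ccccc2)COC1=O | intermediate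
16 | (4S)-4-benzyl-3-{[(2S,3S,4S)-4-{(R)-[4-(benzyloxy)phenyl](hydroxy)methyl}-2-(4-methoxyphenyl)-5-oxooxolan-3-yl]carbonyl}-1,3-oxazolidin-2-one | COc1ccc(cc1)[C@H]1OC(=O)[C@H]([C@@H](O)c2ccc(OCc3ccccc3)cc2)[C@@H]1C(=O)N1[C@@H](Cc2ccccc2)COC1=O | intermediate
17 | (1S,2S,5S,6R)-6-[4-(benzyloxy)phenyl]-2-(4-methoxyphenyl)-3,7-dioxabicyclo[3.3.0]octane-4,8-dione (cis-fused; 4-methoxyphenyl exo, 4-benzyloxyphenyl endo) | COc1ccc(cc1)[C@H]1OC(=O)[C@H]2[C@@H]1C(=O)O[C@H]2c1ccc(OCc2ccccc2)cc1 | intermediate
18 | 1,3,5-trifluorobenzene | Fc1cc(F)cc(F)c1 | starting material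
19 | 1-(benzyloxy)-3,5-difluorobenzene | Fc1cc(F)cc(OCc2ccccc2)c1 | intermediate
20 | 1,3-bis(benzyloxy)-5-fluorobenzene | Fc1cc(OCc2ccccc2)cc(OCc2ccccc2)c1 | intermediate
21 | 1,5-bis(benzyloxy)-2-bromo-3-fluorobenzene | Brc1c(F)cc(OCc2ccccc2)cc1OCc1ccccc1 | intermediate
22 | 2-fluoro-4,6-bis(benzyloxy)phenyllithium | [Li]c1c(F)cc(OCc2ccccc2)cc1OCc1ccccc1 | intermediate
23 | dilithium 4,8-bis[2,4-bis(benzyloxy)-6-fluorophenyl]-6-[4-(benzyloxy)phenyl]-2-(4-methoxyphenyl)-3,7-dioxabicyclo[3.3.0]octane-4,8-bis(olate) (ring-fusion and benzylic centres as in 17; C4 and C8 not defined) | [Li+].[Li+].COc1ccc(cc1)[C@H]1OC([O-])(c3c(F)cc(OCc4ccccc4)cc3OCc3ccccc3)[C@H]2[C@@H]1C([O-])(c1c(F)cc(OCc3ccccc3)cc1OCc1ccccc1)O[C@H]2c1ccc(OCc2ccccc2)cc1 | intermediate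
24 | (1S,2S,3S,4R)-2,3-bis[2,4-bis(benzyloxy)-6-fluorobenzoyl]-4-[4-(benzyloxy)phenyl]-1-(4-methoxyphenyl)butane-1,4-diol | COc1ccc(cc1)[C@@H](O)[C@@H](C(=O)c1c(F)cc(OCc2ccccc2)cc1OCc1ccccc1)[C@H](C(=O)c1c(F)cc(OCc2ccccc2)cc1OCc1ccccc1)[C@@H](O)c1ccc(OCc2ccccc2)cc1 | intermediate
25 | dipotassium 1,4-dialkoxide of 24 | [K+].[K+].COc1ccc(cc1)[C@@H]([O-])[C@@H](C(=O)c1c(F)cc(OCc2ccccc2)cc1OCc1ccccc1)[C@H](C(=O)c1c(F)cc(OCc2ccccc2)cc1OCc1ccccc1)[C@@H]([O-])c1ccc(OCc2ccccc2)cc1 | intermediate
26 | (2S,3S)-5,7-bis(benzyloxy)-3-[(2R,3S)-5,7-bis(benzyloxy)-2-[4-(benzyloxy)phenyl]-4-oxochroman-3-yl]-2-(4-methoxyphenyl)chroman-4-one | COc1ccc([C@H]2Oc3cc(OCc4ccccc4)cc(OCc4ccccc4)c3C(=O)[C@H]2[C@@H]2C(=O)c3c(OCc4ccccc4)cc(OCc4ccccc4)cc3O[C@H]2c2ccc(OCc3ccccc3)cc2)cc1 | intermediate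
27 | (2S,3S)-5,7-dihydroxy-3-[(2R,3S)-5,7-dihydroxy-2-(4-hydroxyphenyl)-4-oxochroman-3-yl]-2-(4-methoxyphenyl)chroman-4-one | COc1ccc([C@H]2Oc3cc(O)cc(O)c3C(=O)[C@H]2[C@@H]2C(=O)c3c(O)cc(O)cc3O[C@H]2c2ccc(O)cc2)cc1 | target

Total: 10 steps. Longest linear sequence: 8 steps (steps 1–5, then 8, 9, 10); the arene branch (steps 6 and 7) joins at step 8.

Least certain steps

Step 8 (key step). Most likely failure: deprotonation of 17 at C3 or C3'' instead of carbonyl addition, followed by β-elimination that opens the other lactone; a lesser risk is premature collapse of the first hemiketalate and a second addition at the same carbon. The cause would be the basicity of a hindered aryllithium toward acidic ring-fusion hydrogens. Fallback, from 17 back to 24: Me2AlN(OMe)Me (from AlMe3 and MeNHOMe·HCl) in CH2Cl2 should open both lactones to the bis(N-methoxy-N-methylamide) diol F1. Et3SiOTf/2,6-lutidine would give its bis(triethylsilyl) ether F2. Reagent 22 (from 21) would add once to each amide at −78 → −40 °C, the chelated tetrahedral intermediate preventing a second addition, to give the bis(silyl ether) diketone F3. HF·pyridine would remove the silyl groups and return 24. The amide α-hydrogens are less acidic than those of the lactone, and the β-leaving group is then a silyl ether instead of a carboxylate.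

Step 9. Most likely failure: retro-aldol cleavage of C2–C3 or C2''–C3'' from the potassium alkoxides, because each is the β-alkoxide of an aryl ketone with an electron-rich aldehyde as the leaving partner; also epimerisation at C3 of the newly closed cis ring if any base survives. Fallback, from 24 back to 26: N-(trimethylsilyl)imidazole would give the bis(trimethylsilyl) ether F4. A catalytic amount of Bu4N[Ph3SiF2] or CsF in DMF (23–50 °C) should trigger a fluoride-relayed silyl-ether SNAr, in which each ring closure releases the fluoride that activates the next silyl ether. A free alkoxide is then present only in catalytic amount and no stoichiometric strong base is used.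

Step 2. Most likely failure: stalling of the magnesium catalyst if silylation of the acid is incomplete and carboxylate binds the metal, or loss of the trimethylsilyl ether while the silyl ester is hydrolysed, after which O1'' would lactonise onto C4 during step 3. Fallback, from 1 back to 8: N-acylation of 1 with purchased monoallyl succinate (t-BuCOCl, Et3N, LiCl) would give the allyl ester imide F5. The same MgCl2/Et3N/Me3SiCl aldol with 5 would give the silyl ether allyl ester F6, isolated after a neutral work-up. Pd(PPh3)4 (cat.) with N-methylaniline would remove the allyl group under near-neutral conditions and deliver 8.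

Step 4. Most likely failure: poor facial selectivity if the auxiliary and the existing C3''/C2'' centres are mismatched, slow enolisation next to the fully substituted C3'', or loss of the silyl ether to the boron Lewis acid. Fallback, from 8 back to 17, by acylation and reduction instead of aldol: 8 would be coupled with 1 instead of 9 (conditions of step 3) to give the bis-(R)-imide F7. NaN(SiMe3)2 and 4-methoxybenzoyl chloride (THF, −78 °C) would acylate the chelated Z-enolate on the face away from the benzyl group to give the β-keto imide F8. This has the same C3 configuration as the boron aldol with the other auxiliary and is protected from enolisation by allylic strain. Zn(BH4)2 would reduce the ketone under chelation control to the syn alcohol F9. Et3N/DMAP would close lactone A to the lactone imide F10. The conditions of step 5 would then give, through the free alcohol F11, compound 17.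

## Further compounds

F1 | step 8 | (2S,3S)-2-[(S)-hydroxy(4-methoxyphenyl)methyl]-3-{(R)-[4-(benzyloxy)phenyl](hydroxy)methyl}-N1,N4-dimethoxy-N1,N4-dimethylbutanediamide | COc1ccc(cc1)[C@@H](O)[C@@H](C(=O)N(C)OC)[C@H](C(=O)N(C)OC)[C@@H](O)c1ccc(OCc2ccccc2)cc1
F2 | step 8 | bis(triethylsilyl) ether of F1 | COc1ccc(cc1)[C@@H](O[Si](CC)(CC)CC)[C@@H](C(=O)N(C)OC)[C@H](C(=O)N(C)OC)[C@@H](O[Si](CC)(CC)CC)c1ccc(OCc2ccccc2)cc1
F3 | step 8 | bis(triethylsilyl) ether of 24 | COc1ccc(cc1)[C@@H](O[Si](CC)(CC)CC)[C@@H](C(=O)c1c(F)cc(OCc2ccccc2)cc1OCc1ccccc1)[C@H](C(=O)c1c(F)cc(OCc2ccccc2)cc1OCc1ccccc1)[C@@H](O[Si](CC)(CC)CC)c1ccc(OCc2ccccc2)cc1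
F4 | step 9 | bis(trimethylsilyl) ether of 24 | COc1ccc(cc1)[C@@H](O[Si](C)(C)C)[C@@H](C(=O)c1c(F)cc(OCc2ccccc2)cc1OCc1ccccc1)[C@H](C(=O)c1c(F)cc(OCc2ccccc2)cc1OCc1ccccc1)[C@@H](O[Si](C)(C)C)c1ccc(OCc2ccccc2)cc1
F5 | step 2 | allyl 4-[(4R)-4-benzyl-2-oxo-1,3-oxazolidin-3-yl]-4-oxobutanoate | C=CCOC(=O)CCC(=O)N1[C@H](Cc2ccccc2)COC1=O
F6 | step 2 | allyl (3S)-4-[(4R)-4-benzyl-2-oxo-1,3-oxazolidin-3-yl]-3-{(R)-[4-(benzyloxy)phenyl][(trimethylsilyl)oxy]methyl}-4-oxobutanoate | C=CCOC(=O)C[C@@H]([C@@H](O[Si](C)(C)C)c1ccc(OCc2ccccc2)cc1)C(=O)N1[C@H](Cc2ccccc2)COC1=O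
F7 | step 4 | succinyl bis-imide as 11 but with the (R)-auxiliary on both C4 and C4'' | O=C(C[C@@H]([C@@H](O[Si](C)(C)C)c1ccc(OCc2ccccc2)cc1)C(=O)N1[C@H](Cc2ccccc2)COC1=O)N1[C@H](Cc2ccccc2)COC1=O
F8 | step 4 | β-keto imide: F7 carrying a 4-methoxybenzoyl group on C3 (S) | COc1ccc(cc1)C(=O)[C@@H](C(=O)N1[C@H](Cc2ccccc2)COC1=O)[C@@H]([C@@H](O[Si](C)(C)C)c1ccc(OCc2ccccc2)cc1)C(=O)N1[C@H](Cc2ccccc2)COC1=O
F9 | step 4 | syn alcohol as 14 but with the (R)-auxiliary on C4 | COc1ccc(cc1)[C@@H](O)[C@@H](C(=O)N1[C@H](Cc2ccccc2)COC1=O)[C@@H]([C@@H](O[Si](C)(C)C)c1ccc(OCc2ccccc2)cc1)C(=O)N1[C@H](Cc2ccccc2)COC1=O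
F10 | step 4 | lactone imide as 15 but with the (R)-auxiliary on C4 | COc1ccc(cc1)[C@H]1OC(=O)[C@H]([C@@H](O[Si](C)(C)C)c2ccc(OCc3ccccc3)cc2)[C@@H]1C(=O)N1[C@H](Cc2ccccc2)COC1=O
F11 | step 4 | hydroxy lactone imide as 16 but with the (R)-auxiliary on C4 | COc1ccc(cc1)[C@H]1OC(=O)[C@H]([C@@H](O)c2ccc(OCc3ccccc3)cc2)[C@@H]1C(=O)N1[C@H](Cc2ccccc2)COC1=O
A1 | alternative 1 | 2'-hydroxychalcone (either alkene isomer) with 4',6'-bis(benzyloxy) and 4-(benzyloxy) groups, carrying at Cα the C3 atom of the all-cis 5,7-bis(benzyloxy)-4-(tert-butyldimethylsilyloxy)-2-(4-methoxyphenyl)flavan | COc1ccc([C@H]2Oc3cc(OCc4ccccc4)cc(OCc4ccccc4)c3[C@@H](O[Si](C)(C)C(C)(C)C)[C@H]2C(=Cc2ccc(OCc3ccccc3)cc2)C(=O)c2c(O)cc(OCc3ccccc3)cc2OCc2ccccc2)cc1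
A2 | alternative 1 | trans-flavanone joined at C3'' to C3 of the all-cis 4-(tert-butyldimethylsilyloxy)flavan | COc1ccc([C@H]2Oc3cc(OCc4ccccc4)cc(OCc4ccccc4)c3[C@@H](O[Si](C)(C)C(C)(C)C)[C@H]2[C@@H]2C(=O)c3c(OCc4ccccc4)cc(OCc4ccccc4)cc3O[C@H]2c2ccc(OCc3ccccc3)cc2)cc1
A3 | alternative 2 | 2,2-dimethyl-7,8-dihydro-4H-1,3-benzodioxine-4,5(6H)-dione 7-ethylene ketal | CC1(C)OC2=C(C(=O)CC3(C2)OCCO3)C(=O)O1
A4 | alternative 2 | 2-(oxomethylene)cyclohexane-1,3-dione 5-ethylene ketal | O=C=C1C(=O)CC2(CC1=O)OCCO2
A5 | alternative 2 | (2R,3S)-5,7-bis(benzyloxy)-2-[4-(benzyloxy)phenyl]-3-[(Z)-2-(4-methoxyphenyl)ethenyl]chroman-4-one | COc1ccc(/C=C\[C@@H]2C(=O)c3c(OCc4ccccc4)cc(OCc4ccccc4)cc3O[C@H]2c2ccc(OCc3ccccc3)cc2)cc1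
A6 | alternative 2 | biflavanone whose ring A is a 5-oxo-7,7-ethylenedioxy-tetrahydro ring | COc1ccc([C@H]2OC3=C(C(=O)CC4(C3)OCCO4)C(=O)[C@H]2[C@@H]2C(=O)c3c(OCc4ccccc4)cc(OCc4ccccc4)cc3O[C@H]2c2ccc(OCc3ccccc3)cc2)cc1
A7 | alternative 3 | 6-diazoacetyl-2,3-cis-2-(4-methoxyphenyl)-2,3-dihydropyran-4-one carrying the pentabenzyl-free trans-flavanone half on C3 | COc1ccc([C@H]2OC(C(=O)C=[N+]=[N-])=CC(=O)[C@H]2[C@@H]2C(=O)c3c(OCc4ccccc4)cc(OCc4ccccc4)cc3O[C@H]2c2ccc(OCc3ccccc3)cc2)cc1
A8 | alternative 3 | (triisopropylsiloxy)acetylene | C#CO[Si](C(C)C)(C(C)C)C(C)C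
A9 | alternative 3 | biflavanone with free 5-OH and 7-triisopropylsilyl ether on ring A, benzyl ethers elsewhere | COc1ccc([C@H]2Oc3cc(O[Si](C(C)C)(C(C)C)C(C)C)cc(O)c3C(=O)[C@H]2[C@@H]2C(=O)c3c(OCc4ccccc4)cc(OCc4ccccc4)cc3O[C@H]2c2ccc(OCc3ccccc3)cc2)cc1
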